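**Strategy.** Everything rests on not coupling two arenes: ring A of unit 2 (C4a, C5, C6, C7, C8, C8a), a resorcinol fused to a 2-aryl-4-pyranone, is cut at C8–C7 and C6–C5. Its C8 then becomes an acidic CH2 that links C6 of the unit 1 flavone to a 6-aryl-4-pyranone carrying a methyl ester on the adjacent carbon. In one flask the lateral carbanion is C-acetylated and the new methyl ketone enolate closes on that ester (Dieckmann), which builds ring A and turns the sp2–sp3 bond into the biaryl axis. The CH2 group derives from an aromatic Claisen rearrangement to C6, the only free ortho position of the 5-O-allyl flavone.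

Key step: step 11

Assumption: the target SMILES gives no configuration for the hindered 6,8''-biaryl axis, so the axis is formed without control (racemate); the target has no stereogenic carbon.

Locants: flavone numbering is used for both units (unit 1 = the 7-methoxyflavone linked through C6; unit 2 = the flavone linked through C8). The monocyclic pyranone carries its own locants: O1, C2 (CH2 group), C3 (ester), C4 (C=O), C5 (H), C6 (aryl).

**Route**

Step 1
Reactants: 1 2',6'-dihydroxy-4'-methoxyacetophenone; 2 4-(benzyloxy)benzoyl chloride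
Product: 4 2-[4-(benzyloxy)phenyl]-5-hydroxy-7-methoxy-4H-chromen-4-one, via aryl beta-diketone 3 (not isolated)
Conditions: LiN(SiMe3)2 (4 equiv, 1 M in THF), THF, −78 to −10 °C; 2, −78 °C to rt; aq HCl; then TsOH·H2O (cat.), toluene, 110 °C
Reagents that add atoms: 4-(benzyloxy)benzoyl chloride (2), O=C(Cl)c1ccc(OCc2ccccc2)cc1
Why: Excess base turns 1 into its phenoxide–enolate polyanion, which is aroylated on carbon by 2 (Claisen-type acylation, the one-flask form of the Baker–Venkataraman route), and acid-catalysed cyclodehydration of 3 closes the pyranone; 1 is symmetric, so either phenol gives the same flavone, and the sulfonic acid catalyst is mild enough for the benzyl ether.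

Step 2
Reactants: 4 2-[4-(benzyloxy)phenyl]-5-hydroxy-7-methoxy-4H-chromen-4-one; 5 allyl bromide
Product: 6 2-[4-(benzyloxy)phenyl]-7-methoxy-5-(prop-2-en-1-yloxy)-4H-chromen-4-one
Conditions: K2CO3, DMF, 60 °C
Reagents that add atoms: allyl bromide (5), C=CCBr
Why: Williamson etherification of the only hydroxyl group; the hydrogen-bonded 5-OH reacts slowly but without competition with the allylic halide in DMF.

Step 3
Reactants: 6 2-[4-(benzyloxy)phenyl]-7-methoxy-5-(prop-2-en-1-yloxy)-4H-chromen-4-one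
Product: 7 2-[4-(benzyloxy)phenyl]-5-hydroxy-7-methoxy-6-(prop-2-en-1-yl)-4H-chromen-4-one
Conditions: N,N-diethylaniline, 200 °C, argon
Reagents that add atoms: none
Why: Aromatic Claisen rearrangement ([3,3]-sigmatropic shift): of the two carbons ortho to O5, C4a is quaternary, so the allyl group can arrive only at C6, and enolisation of the dienone restores the chelated 5-OH; no stereocentre is formed.

Step 4
Reactants: 7 2-[4-(benzyloxy)phenyl]-5-hydroxy-7-methoxy-6-(prop-2-en-1-yl)-4H-chromen-4-one; 8 benzyl bromide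
Product: 9 5-(benzyloxy)-2-[4-(benzyloxy)phenyl]-7-methoxy-6-(prop-2-en-1-yl)-4H-chromen-4-one
Conditions: K2CO3, Bu4NI (cat.), DMF, 70 °C
Reagents that add atoms: benzyl bromide (8), BrCc1ccccc1
Why: Williamson benzylation; carbonate in warm DMF with iodide catalysis overcomes the hydrogen bond to the C4 carbonyl and the flanking allyl group, and no other acidic site competes.

Step 5
Reactants: 9 5-(benzyloxy)-2-[4-(benzyloxy)phenyl]-7-methoxy-6-(prop-2-en-1-yl)-4H-chromen-4-one
Product: 10 {5-(benzyloxy)-2-[4-(benzyloxy)phenyl]-7-methoxy-4-oxo-4H-chromen-6-yl}acetaldehyde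
Conditions: OsO4 (cat.), NaIO4, 2,6-lutidine, dioxane–H2O, rt
Reagents that add atoms: OsO4 (oxygen donor, catalytic), O=[Os](=O)(=O)=O; NaIO4 (terminal oxidant), [Na+].[O-]I(=O)(=O)=O
Why: Lemieux–Johnson oxidation: OsO4 dihydroxylates the isolated monosubstituted alkene far faster than the conjugated C2=C3 bond of the flavone, NaIO4 cleaves the diol and re-oxidises osmium, and 2,6-lutidine suppresses over-oxidation.

Step 6
Reactants: 10 {5-(benzyloxy)-2-[4-(benzyloxy)phenyl]-7-methoxy-4-oxo-4H-chromen-6-yl}acetaldehyde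
Product: 11 {5-(benzyloxy)-2-[4-(benzyloxy)phenyl]-7-methoxy-4-oxo-4H-chromen-6-yl}acetic acid
Conditions: NaClO2, NaH2PO4, 2-methylbut-2-ene, tBuOH–THF–H2O, rt
Reagents that add atoms: sodium chlorite, [Na+].[O-]Cl=O
Why: Pinnick oxidation: chlorous acid oxidises the aldehyde under buffered conditions that leave benzyl ethers and the flavone untouched, while 2-methylbut-2-ene traps HOCl before it can chlorinate the electron-rich ring.

Step 7
Reactants: 11 {5-(benzyloxy)-2-[4-(benzyloxy)phenyl]-7-methoxy-4-oxo-4H-chromen-6-yl}acetic acid; 12 Meldrum's acid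
Product: 14 methyl 4-{5-(benzyloxy)-2-[4-(benzyloxy)phenyl]-7-methoxy-4-oxo-4H-chromen-6-yl}-3-oxobutanoate, via acyl Meldrum's acid 13 (not isolated)
Conditions: DCC, DMAP, CH2Cl2, 0 °C to rt; filter, acid wash; then MeOH–toluene, 80 °C
Reagents that add atoms: Meldrum's acid (12), CC1(C)OC(=O)CC(=O)O1; methanol, CO
Why: Carbodiimide-mediated C-acylation of Meldrum's acid, then methanolysis of 13 through its acylketene with loss of acetone and CO2 (Meldrum's acid β-keto ester synthesis).

Step 8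
Reactants: 15 1-(benzyloxy)-4-ethynylbenzene
Product: 16 3-[4-(benzyloxy)phenyl]prop-2-ynoic acid
Conditions: nBuLi, THF, −78 °C; CO2; aq HCl
Reagents that add atoms: carbon dioxide, O=C=O
Why: The terminal alkyne C–H is the most acidic site, and the lithium acetylide adds to CO2 (acetylide carboxylation).

Step 9
Reactants: 16 3-[4-(benzyloxy)phenyl]prop-2-ynoic acid
Product: 17 3-[4-(benzyloxy)phenyl]prop-2-ynoyl chloride
Conditions: (COCl)2, DMF (cat.), CH2Cl2, 0 °C to rt; used crude
Reagents that add atoms: oxalyl chloride, O=C(Cl)C(=O)Cl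
Why: Acid chloride formation through the Vilsmeier-type chloroiminium salt, at low temperature so that the alkyne does not add HCl.

Step 10
Reactants: 14 methyl 4-{5-(benzyloxy)-2-[4-(benzyloxy)phenyl]-7-methoxy-4-oxo-4H-chromen-6-yl}-3-oxobutanoate; 17 3-[4-(benzyloxy)phenyl]prop-2-ynoyl chloride
Product: 19 methyl 6-[4-(benzyloxy)phenyl]-2-({5-(benzyloxy)-2-[4-(benzyloxy)phenyl]-7-methoxy-4-oxo-4H-chromen-6-yl}methyl)-4-oxo-4H-pyran-3-carboxylate, via ynoyl keto ester 18 (not isolated)
Conditions: MgCl2, pyridine, CH2Cl2, 0 °C; 17, 0 °C to rt; aq HCl; then Et3N (cat.), MeCN, rt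
Reagents that add atoms: acid chloride 17, O=C(Cl)C#Cc1ccc(OCc2ccccc2)cc1
Why: MgCl2 and pyridine form the chelated magnesium enolate of 14, which is acylated on carbon by 17 (soft-enolisation C-acylation), and in 18 the enol oxygen of the arylacetyl carbonyl adds to the ynone β-carbon in a 6-endo-dig oxa-Michael closure, the classical γ-pyrone synthesis from acetylenic acid chlorides and β-keto esters, which necessarily places the ester next to the CH2-bearing carbon.

Step 11
Reactants: 19 methyl 6-[4-(benzyloxy)phenyl]-2-({5-(benzyloxy)-2-[4-(benzyloxy)phenyl]-7-methoxy-4-oxo-4H-chromen-6-yl}methyl)-4-oxo-4H-pyran-3-carboxylate; 20 1-acetylimidazole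
Product: 22 5-(benzyloxy)-2-[4-(benzyloxy)phenyl]-6-{2-[4-(benzyloxy)phenyl]-5,7-dihydroxy-4-oxo-4H-chromen-8-yl}-7-methoxy-4H-chromen-4-one, via C-acetyl ketone 21 (not isolated)
Conditions: LiN(iPr)2 (2.2 equiv, commercial solution), THF, −78 °C; 20 (1.1 equiv), −78 °C; LiN(iPr)2 (2 equiv), −78 °C to rt; aq HCl
Reagents that add atoms: 1-acetylimidazole (20), CC(=O)n1ccnc1
Why: Proposed new method: LiN(iPr)2 removes a proton from the CH2 group of 19, which is benzylic and vinylogously alpha to both the pyranone C4 carbonyl and the C3 ester, and the delocalised anion is acetylated by 20 at the exocyclic carbon (C8–C7 bond of unit 2), the only site whose attack keeps the pyranone intact, to give 21, whose more acidic methine is deprotonated at once by the remaining base. The second portion of base then forms the terminal methyl ketone enolate (a dianion of the 1,3-dicarbonyl type), which attacks the neighbouring ester in a 6-(enolexo)-exo-trig Dieckmann closure (C6–C5 bond); loss of methoxide and enolisation of the cyclohexenedione give the aromatic 5,7-dihydroxy ring A fused to the pyranone, that is, the unit 2 flavone. The closest known reaction types are acylation of lateral ortho-toluate carbanions followed by Dieckmann closure to naphthalene-1,3-diols and lateral lithiation of 2-alkyl-4-pyranones, and the proposal merges them on a pyranone ester. No stereocentre is created: the methine carbon of 21 is racemic and becomes sp2 on aromatisation, and the tetra-ortho-substituted axis forms as the racemate. The step needs acetylation on carbon and not on oxygen, closure without opening of either pyranone ring, and no metalation of the vinylic C–H positions of the flavone and pyranone; the soft carbanion paired with an acyl imidazole, the electron-rich anionic state of the pyranone, the fact that only the C3 ester lies within six-ring reach of the methyl ketone enolate, and the portionwise addition of base are meant to secure this.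

Step 12
Reactants: 22 5-(benzyloxy)-2-[4-(benzyloxy)phenyl]-6-{2-[4-(benzyloxy)phenyl]-5,7-dihydroxy-4-oxo-4H-chromen-8-yl}-7-methoxy-4H-chromen-4-one
Product: 23 6-[5,7-dihydroxy-2-(4-hydroxyphenyl)-4-oxo-4H-chromen-8-yl]-5-hydroxy-2-(4-hydroxyphenyl)-7-methoxy-4H-chromen-4-one (target, CNP0246647.0)
Conditions: H2 (1 atm), Pd/C (10%), THF–MeOH, rt
Reagents that add atoms: none
Why: Catalytic hydrogenolysis of the three aryl benzyl ethers; benzylic C–O cleavage is much faster than saturation of the flavone C2=C3 bonds at ambient pressure, and the 7-methoxy group is inert.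

**Compound list**

1 | 2',6'-dihydroxy-4'-methoxyacetophenone | CC(=O)c1c(O)cc(OC)cc1O | starting material
2 | 4-(benzyloxy)benzoyl chloride | O=C(Cl)c1ccc(OCc2ccccc2)cc1 | starting material
3 | 1-[4-(benzyloxy)phenyl]-3-(2,6-dihydroxy-4-methoxyphenyl)propane-1,3-dione (formed in the flask) | COc1cc(O)c(C(=O)CC(=O)c2ccc(OCc3ccccc3)cc2)c(O)c1 | intermediate
4 | 2-[4-(benzyloxy)phenyl]-5-hydroxy-7-methoxy-4H-chromen-4-one | COc1cc2oc(-c3ccc(OCc4ccccc4)cc3)cc(=O)c2c(O)c1 | intermediate
5 | allyl bromide (3-bromoprop-1-ene) | C=CCBr | starting material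
6 | 2-[4-(benzyloxy)phenyl]-7-methoxy-5-(prop-2-en-1-yloxy)-4H-chromen-4-one | COc1cc2oc(-c3ccc(OCc4ccccc4)cc3)cc(=O)c2c(OCC=C)c1 | intermediate
7 | 2-[4-(benzyloxy)phenyl]-5-hydroxy-7-methoxy-6-(prop-2-en-1-yl)-4H-chromen-4-one | COc1cc2oc(-c3ccc(OCc4ccccc4)cc3)cc(=O)c2c(O)c1CC=C | intermediate
8 | benzyl bromide | BrCc1ccccc1 | starting material
9 | 5-(benzyloxy)-2-[4-(benzyloxy)phenyl]-7-methoxy-6-(prop-2-en-1-yl)-4H-chromen-4-one | COc1cc2oc(-c3ccc(OCc4ccccc4)cc3)cc(=O)c2c(OCc2ccccc2)c1CC=C | intermediate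
10 | {5-(benzyloxy)-2-[4-(benzyloxy)phenyl]-7-methoxy-4-oxo-4H-chromen-6-yl}acetaldehyde | COc1cc2oc(-c3ccc(OCc4ccccc4)cc3)cc(=O)c2c(OCc2ccccc2)c1CC=O | intermediate
11 | {5-(benzyloxy)-2-[4-(benzyloxy)phenyl]-7-methoxy-4-oxo-4H-chromen-6-yl}acetic acid | COc1cc2oc(-c3ccc(OCc4ccccc4)cc3)cc(=O)c2c(OCc2ccccc2)c1CC(=O)O | intermediate
12 | Meldrum's acid (2,2-dimethyl-1,3-dioxane-4,6-dione) | CC1(C)OC(=O)CC(=O)O1 | starting material
13 | 5-(2-{5-(benzyloxy)-2-[4-(benzyloxy)phenyl]-7-methoxy-4-oxo-4H-chromen-6-yl}-1-hydroxyethylidene)-2,2-dimethyl-1,3-dioxane-4,6-dione (formed in the flask) | COc1cc2oc(-c3ccc(OCc4ccccc4)cc3)cc(=O)c2c(OCc2ccccc2)c1CC(O)=C1C(=O)OC(C)(C)OC1=O | intermediate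
14 | methyl 4-{5-(benzyloxy)-2-[4-(benzyloxy)phenyl]-7-methoxy-4-oxo-4H-chromen-6-yl}-3-oxobutanoate | COc1cc2oc(-c3ccc(OCc4ccccc4)cc3)cc(=O)c2c(OCc2ccccc2)c1CC(=O)CC(=O)OC | intermediate
15 | 1-(benzyloxy)-4-ethynylbenzene | C#Cc1ccc(OCc2ccccc2)cc1 | starting material
16 | 3-[4-(benzyloxy)phenyl]prop-2-ynoic acid | OC(=O)C#Cc1ccc(OCc2ccccc2)cc1 | intermediate
17 | 3-[4-(benzyloxy)phenyl]prop-2-ynoyl chloride | O=C(Cl)C#Cc1ccc(OCc2ccccc2)cc1 | intermediate
18 | methyl 5-[4-(benzyloxy)phenyl]-2-({5-(benzyloxy)-2-[4-(benzyloxy)phenyl]-7-methoxy-4-oxo-4H-chromen-6-yl}acetyl)-3-oxopent-4-ynoate (formed in the flask, drawn as the triketo tautomer) | COc1cc2oc(-c3ccc(OCc4ccccc4)cc3)cc(=O)c2c(OCc2ccccc2)c1CC(=O)C(C(=O)OC)C(=O)C#Cc1ccc(OCc2ccccc2)cc1 | intermediate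
19 | methyl 6-[4-(benzyloxy)phenyl]-2-({5-(benzyloxy)-2-[4-(benzyloxy)phenyl]-7-methoxy-4-oxo-4H-chromen-6-yl}methyl)-4-oxo-4H-pyran-3-carboxylate | COc1cc2oc(-c3ccc(OCc4ccccc4)cc3)cc(=O)c2c(OCc2ccccc2)c1CC1=C(C(=O)OC)C(=O)C=C(c2ccc(OCc3ccccc3)cc2)O1 | intermediate
20 | 1-acetylimidazole | CC(=O)n1ccnc1 | starting material
21 | methyl 6-[4-(benzyloxy)phenyl]-2-(1-{5-(benzyloxy)-2-[4-(benzyloxy)phenyl]-7-methoxy-4-oxo-4H-chromen-6-yl}-2-oxopropyl)-4-oxo-4H-pyran-3-carboxylate (racemic, formed in the flask) | COc1cc2oc(-c3ccc(OCc4ccccc4)cc3)cc(=O)c2c(OCc2ccccc2)c1C(C(C)=O)C1=C(C(=O)OC)C(=O)C=C(c2ccc(OCc3ccccc3)cc2)O1 | intermediate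
22 | 5-(benzyloxy)-2-[4-(benzyloxy)phenyl]-6-{2-[4-(benzyloxy)phenyl]-5,7-dihydroxy-4-oxo-4H-chromen-8-yl}-7-methoxy-4H-chromen-4-one (racemic axis) | COc1cc2oc(-c3ccc(OCc4ccccc4)cc3)cc(=O)c2c(OCc2ccccc2)c1-c1c(O)cc(O)c2c(=O)cc(-c3ccc(OCc4ccccc4)cc3)oc12 | intermediate
23 | 6-[5,7-dihydroxy-2-(4-hydroxyphenyl)-4-oxo-4H-chromen-8-yl]-5-hydroxy-2-(4-hydroxyphenyl)-7-methoxy-4H-chromen-4-one (6,8''-biapigenin 7-methyl ether, racemic axis) | COc1cc2oc(-c3ccc(O)cc3)cc(=O)c2c(O)c1-c1c(O)cc(O)c2c(=O)cc(-c3ccc(O)cc3)oc12 | target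

**Count**

Total steps: 12 (ten in the main line, two in the side branch to 17). Longest linear sequence: 10 steps (steps 1–7, 10, 11, 12).

**Steps most likely to fail**

1. Step 11 (the step labelled as a proposed new method).
   - What may go wrong: acetylation at the crowded benzylic carbon may be slow, so the electrophile is consumed by the amide base. Free base may metalate the vinylic C–H positions. The closure may stall at the stage of 21 because the delocalised anion lowers the electrophilicity of the ester.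
   - Fallback (known chemistry, Suzuki–Miyaura coupling of two flavones): it sets out from 4 and returns at 23. Iodination of 4 ortho to its free 5-OH (benzyltrimethylammonium dichloroiodate, CaCO3, CH2Cl2–MeOH, rt) should give 2-[4-(benzyloxy)phenyl]-5-hydroxy-6-iodo-7-methoxy-4H-chromen-4-one F1, and benzylation (8, K2CO3, DMF) its ether 5-(benzyloxy)-2-[4-(benzyloxy)phenyl]-6-iodo-7-methoxy-4H-chromen-4-one F2. Commercial apigenin is perbenzylated (8, K2CO3, DMF, 80 °C) to 5,7-bis(benzyloxy)-2-[4-(benzyloxy)phenyl]-4H-chromen-4-one F3, iodinated at C8 (I2, CF3CO2Ag, CH2Cl2) to 5,7-bis(benzyloxy)-2-[4-(benzyloxy)phenyl]-8-iodo-4H-chromen-4-one F4 and borylated (bis(pinacolato)diboron, PdCl2(dppf), KOAc, dioxane, 90 °C) to 5,7-bis(benzyloxy)-2-[4-(benzyloxy)phenyl]-8-(4,4,5,5-tetramethyl-1,3,2-dioxaborolan-2-yl)-4H-chromen-4-one F5. Coupling of F2 with F5 (Pd(OAc)2, SPhos, K3PO4, toluene–H2O, 100 °C) should give the pentabenzyl ether 5-(benzyloxy)-2-[4-(benzyloxy)phenyl]-6-{5,7-bis(benzyloxy)-2-[4-(benzyloxy)phenyl]-4-oxo-4H-chromen-8-yl}-7-methoxy-4H-chromen-4-one F6, and hydrogenolysis under the conditions of step 12 gives 23.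

2. Step 10.
   - What may go wrong: the enolate may be acylated on oxygen, nucleophiles may add to the triple bond of the acid chloride, or the ring may close only partly.
   - Fallback (aroylketene cycloaddition in place of ynone cyclisation): it sets out from 14 and returns at 19. Acylation of 12 with 2 (pyridine, DMAP, CH2Cl2) gives 5-{[4-(benzyloxy)phenyl](hydroxy)methylidene}-2,2-dimethyl-1,3-dioxane-4,6-dione F7. Condensation of 14 with pyrrolidine (TsOH cat., toluene, water removal) gives the enamino ester methyl (2E)-4-{5-(benzyloxy)-2-[4-(benzyloxy)phenyl]-7-methoxy-4-oxo-4H-chromen-6-yl}-3-(pyrrolidin-1-yl)but-2-enoate F8. Heating F7 (2 equiv) with F8 in toluene at 110 °C releases the aroylketene, which should add to the enamine double bond in a [4+2] manner; elimination of pyrrolidine from the adduct then leaves only the 4-pyranone 19.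

3. Step 3.
   - What may go wrong: at 200 °C the allyl group may move on to C8 by a further Cope shift, the ortho-allylphenol may cyclise to a dihydrofuran, or the allyl ether may simply cleave.
   - Fallback (ortho-formylation and one-carbon homologation in place of the sigmatropic route): it sets out from 4 and returns at 10, bypassing steps 2–5. Magnesium-mediated ortho-formylation (MgCl2, Et3N, paraformaldehyde, MeCN, reflux), which can only reach C6, should give 2-[4-(benzyloxy)phenyl]-5-hydroxy-7-methoxy-4-oxo-4H-chromene-6-carbaldehyde F9. Benzylation (8, K2CO3, DMF) gives 5-(benzyloxy)-2-[4-(benzyloxy)phenyl]-7-methoxy-4-oxo-4H-chromene-6-carbaldehyde F10. Wittig reaction with Ph3P=CHOMe (from the phosphonium chloride and KOtBu, THF, 0 °C) gives the enol ether 5-(benzyloxy)-2-[4-(benzyloxy)phenyl]-7-methoxy-6-(2-methoxyethenyl)-4H-chromen-4-one F11 (E/Z mixture), and mild acid hydrolysis (aq HCl, THF) gives 10.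

**Further compounds**

F1 | step 11 | 2-[4-(benzyloxy)phenyl]-5-hydroxy-6-iodo-7-methoxy-4H-chromen-4-one | COc1cc2oc(-c3ccc(OCc4ccccc4)cc3)cc(=O)c2c(O)c1I
F2 | step 11 | 5-(benzyloxy)-2-[4-(benzyloxy)phenyl]-6-iodo-7-methoxy-4H-chromen-4-one | COc1cc2oc(-c3ccc(OCc4ccccc4)cc3)cc(=O)c2c(OCc2ccccc2)c1I
F3 | step 11 | 5,7-bis(benzyloxy)-2-[4-(benzyloxy)phenyl]-4H-chromen-4-one | O=c1cc(-c2ccc(OCc3ccccc3)cc2)oc2cc(OCc3ccccc3)cc(OCc3ccccc3)c12
F4 | step 11 | 5,7-bis(benzyloxy)-2-[4-(benzyloxy)phenyl]-8-iodo-4H-chromen-4-one | O=c1cc(-c2ccc(OCc3ccccc3)cc2)oc2c(I)c(OCc3ccccc3)cc(OCc3ccccc3)c12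
F5 | step 11 | 5,7-bis(benzyloxy)-2-[4-(benzyloxy)phenyl]-8-(4,4,5,5-tetramethyl-1,3,2-dioxaborolan-2-yl)-4H-chromen-4-one | O=c1cc(-c2ccc(OCc3ccccc3)cc2)oc2c(B3OC(C)(C)C(C)(C)O3)c(OCc3ccccc3)cc(OCc3ccccc3)c12
F6 | step 11 | 5-(benzyloxy)-2-[4-(benzyloxy)phenyl]-6-{5,7-bis(benzyloxy)-2-[4-(benzyloxy)phenyl]-4-oxo-4H-chromen-8-yl}-7-methoxy-4H-chromen-4-one | COc1cc2oc(-c3ccc(OCc4ccccc4)cc3)cc(=O)c2c(OCc2ccccc2)c1-c1c(OCc2ccccc2)cc(OCc2ccccc2)c2c(=O)cc(-c3ccc(OCc4ccccc4)cc3)oc12
F7 | step 10 | 5-{[4-(benzyloxy)phenyl](hydroxy)methylidene}-2,2-dimethyl-1,3-dioxane-4,6-dione | CC1(C)OC(=O)C(=C(O)c2ccc(OCc3ccccc3)cc2)C(=O)O1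
F8 | step 10 | methyl (2E)-4-{5-(benzyloxy)-2-[4-(benzyloxy)phenyl]-7-methoxy-4-oxo-4H-chromen-6-yl}-3-(pyrrolidin-1-yl)but-2-enoate | COc1cc2oc(-c3ccc(OCc4ccccc4)cc3)cc(=O)c2c(OCc2ccccc2)c1C/C(=C\C(=O)OC)N1CCCC1
F9 | step 3 | 2-[4-(benzyloxy)phenyl]-5-hydroxy-7-methoxy-4-oxo-4H-chromene-6-carbaldehyde | COc1cc2oc(-c3ccc(OCc4ccccc4)cc3)cc(=O)c2c(O)c1C=O
F10 | step 3 | 5-(benzyloxy)-2-[4-(benzyloxy)phenyl]-7-methoxy-4-oxo-4H-chromene-6-carbaldehyde | COc1cc2oc(-c3ccc(OCc4ccccc4)cc3)cc(=O)c2c(OCc2ccccc2)c1C=O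
F11 | step 3 | 5-(benzyloxy)-2-[4-(benzyloxy)phenyl]-7-methoxy-6-(2-methoxyethenyl)-4H-chromen-4-one (E/Z mixture) | COc1cc2oc(-c3ccc(OCc4ccccc4)cc3)cc(=O)c2c(OCc2ccccc2)c1C=COC
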